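A direct plan would take 5-bromovanillin A1, exchange its methyl ether for two silyl ethers, attach the prenyl group by Stille coupling (aldehyde A2), add a methoxyacetate enolate and oxidise to the β-keto ester A3, fuse A3 with phloroglucinol A4 near 240 °C to close ring C (silylated flavone A5), and desilylate.
Its weakest step would be the melt condensation: ring C would close by chance (chromone or coumarin, C- or O-acylation) at a temperature the silyl ethers and the prenyl group must survive, and this on the most valuable intermediate.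
The second would be the palladium-mediated prenyl transfer to a bromide beside a bulky silyloxy group: linear against branched coupling would rest on the allylpalladium intermediate and would not be controlled.
The third would be the run-up: demethylation, silylation, aldol addition and oxidation would be four steps for one C–C bond, and would make two stereocentres only to destroy them.

Plan of the new route
The retrosynthesis cuts ring A at C5–C6, C7–C8 and C4a–C5 (ketene + ynol ether benzannulation), then the C2–C1' bond (Suzuki coupling) and the aryl–prenyl bond (aryl metal on prenyl bromide).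
Ring C is bought as comenic acid, which supplies O1, C2, C3 with its oxygen, C4(=O), C4a and C8a; its carboxyl carbon becomes C5 with the 5-OH after a Wolff shift. Ring B is attached second and ring A is built last.
The enabling feature: ring A is a resorcinol (O5 and O7 meta, H on C6 and C8) fused at C4a–C8a to a 3-oxygenated 4-pyranone, and C8a has only one carbon neighbour (C4a) at which a 6π closure can end.
No phenolic melt and no allylpalladium step occur: ring A closes by an electrocyclisation with one possible site at 90 °C or below, and the prenyl group enters by SN2 attack at its primary carbon.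
Protecting groups are put on once and no stereocentre is made.
Key step: step 10

Remark: comenic acid (5-hydroxy-4-oxo-4H-pyran-2-carboxylic acid) is taken as a catalogue compound; it is otherwise one oxidation from kojic acid.

Step 1
Reactants: 1 comenic acid (5-hydroxy-4-oxo-4H-pyran-2-carboxylic acid)
Product: 2 6-bromo-5-hydroxy-4-oxo-4H-pyran-2-carboxylic acid
Conditions: Br2 (1.05 equiv), H2O, 0 °C → rt
Reagents that add atoms: bromine, BrBr
Why: Electrophilic substitution of the enolic 3-hydroxy-4-pyranone at C6, the carbon ortho to the hydroxyl, which is where kojic and comenic acids take up halogen as a phenol would, while C3 between the carbonyl and the carboxyl-bearing carbon is deactivated.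

Step 2
Reactants: 2 6-bromo-5-hydroxy-4-oxo-4H-pyran-2-carboxylic acid
Product: 3 methyl 6-bromo-5-methoxy-4-oxo-4H-pyran-2-carboxylate
Conditions: Me2SO4 (2.5 equiv), K2CO3, acetone, reflux
Reagents that add atoms: dimethyl sulfate, COS(=O)(=O)OC
Why: SN2 methylation of the enolic oxygen and of the carboxylate (Williamson-type O-alkylation) with a mild carbonate base and no iodide, so that the vinylogous acyl bromide is neither displaced nor exchanged.

Step 3
Reactants: 4 3-bromo-5-chloro-2-hydroxybenzaldehyde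
Product: 5 3-bromo-5-chlorobenzene-1,2-diol
Conditions: H2O2 (30 %, 1.2 equiv), NaOH (1 M aq), 0 °C → rt; then HCl
Reagents that add atoms: hydrogen peroxide, OO
Why: Dakin oxidation, in which hydroperoxide adds to the aldehyde of the ortho-phenoxide, the aryl group migrates to oxygen and the aryl formate is hydrolysed to the catechol with both halogens untouched.

Step 4
Reactants: 5 3-bromo-5-chlorobenzene-1,2-diol
Product: 6 1-bromo-5-chloro-2,3-bis(triisopropylsilyloxy)benzene
Conditions: TIPSOTf (2.4 equiv), 2,6-lutidine, CH2Cl2, 0 °C → rt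
Reagents that add atoms: triisopropylsilyl trifluoromethanesulfonate, CC(C)[Si](OS(=O)(=O)C(F)(F)F)(C(C)C)C(C)C
Why: O-silylation with a silyl triflate and a hindered pyridine base is reactive enough for the oxygen flanked by bromine and the first silyloxy group and gives aryl silyl ethers that stand organometallics and mild aqueous base but fall to fluoride.

Step 5
Reactants: 6 1-bromo-5-chloro-2,3-bis(triisopropylsilyloxy)benzene; 7 1-bromo-3-methylbut-2-ene (prenyl bromide)
Product: 9 5-chloro-1-(3-methylbut-2-en-1-yl)-2,3-bis(triisopropylsilyloxy)benzene, via arylmagnesium chloride 8 (not isolated)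
Conditions: i-PrMgCl·LiCl (1.2 equiv), THF, 0 °C → rt; CuI (10 mol %), 7 (1.3 equiv), −20 °C → rt
Reagents that add atoms: none
Why: Bromine–magnesium exchange takes only the C–Br bond (weaker than C–Cl and activated by the ortho oxygen), and copper-catalysed SN2 allylation of the aryl metal at the primary carbon of 7 gives the linear prenyl arene, since attack at the tertiary end would have to build a quaternary benzylic carbon beside a triisopropylsilyloxy group.

Step 6
Reactants: 9 5-chloro-1-(3-methylbut-2-en-1-yl)-2,3-bis(triisopropylsilyloxy)benzene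
Product: 10 2-[3-(3-methylbut-2-en-1-yl)-4,5-bis(triisopropylsilyloxy)phenyl]-4,4,5,5-tetramethyl-1,3,2-dioxaborolane
Conditions: B2pin2 (1.3 equiv), Pd2(dba)3 (2 mol %), XPhos (8 mol %), KOAc, dioxane, 100 °C
Reagents that add atoms: bis(pinacolato)diboron, CC1(C)OB(B2OC(C)(C)C(C)(C)O2)OC1(C)C
Why: Miyaura borylation, in which the unhindered aryl chloride adds oxidatively to zerovalent palladium carrying a bulky biarylphosphine and acetate-assisted transmetalation with the diboron and reductive elimination follow, leaving the trisubstituted alkene and the silyl ethers alone.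

Step 7
Reactants: 3 methyl 6-bromo-5-methoxy-4-oxo-4H-pyran-2-carboxylate; 10 2-[3-(3-methylbut-2-en-1-yl)-4,5-bis(triisopropylsilyloxy)phenyl]-4,4,5,5-tetramethyl-1,3,2-dioxaborolane
Product: 12 5-methoxy-6-[3-(3-methylbut-2-en-1-yl)-4,5-bis(triisopropylsilyloxy)phenyl]-4-oxo-4H-pyran-2-carboxylic acid, via methyl ester 11 (not isolated)
Conditions: Pd(dppf)Cl2 (3 mol %), K3PO4 (2 equiv), dioxane/H2O (10:1), 50 °C; then LiOH (aq, 1.5 equiv), 0 °C → rt; 1 M HCl to pH 3 at 0 °C
Reagents that add atoms: lithium hydroxide, [Li+].[OH-]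
Why: Suzuki–Miyaura coupling at the vinylogous acyl bromide (fast oxidative addition of a β-bromo enone to zerovalent palladium) sets the C2–C1' bond, and the activated pyranone-2-carboxylate is then saponified in the same flask far faster than aryl triisopropylsilyl ethers are cleaved.

Step 8
Reactants: 12 5-methoxy-6-[3-(3-methylbut-2-en-1-yl)-4,5-bis(triisopropylsilyloxy)phenyl]-4-oxo-4H-pyran-2-carboxylic acid
Product: 14 2-(2-diazoacetyl)-5-methoxy-6-[3-(3-methylbut-2-en-1-yl)-4,5-bis(triisopropylsilyloxy)phenyl]-4H-pyran-4-one, via acid chloride 13 (not isolated)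
Conditions: 1-chloro-N,N,2-trimethylprop-1-en-1-amine (1.1 equiv), CH2Cl2, 0 °C; then TMSCHN2 (2.2 equiv), THF/MeCN, 0 °C → rt
Reagents that add atoms: (trimethylsilyl)diazomethane, C[Si](C)(C)C=[N+]=[N-]
Why: The chloroenamine makes the acid chloride under neutral conditions (no HCl for the prenyl alkene, no chloropyrylium formation at the ring carbonyl), and C-acylation of the silyldiazomethane with loss of Me3SiCl gives the diazomethyl ketone, the first half of an Arndt–Eistert sequence.

Step 9
Reactants: 15 2-(trimethylsilyl)ethanol; 16 trichloroethene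
Product: 19 [2-(trimethylsilyl)ethoxy]ethyne, via dichlorovinyl ether 17 (not isolated), via lithium alkynyl ether 18 (not isolated)
Conditions: KH, THF, 0 °C; 16, −50 °C → rt; then n-BuLi (2.4 equiv), −78 → −40 °C; MeOH, −78 °C; distil under reduced pressure
Reagents that add atoms: none
Why: Alkoxyacetylene synthesis from trichloroethene, in which the alkoxide adds anti to dichloroacetylene formed in situ and n-BuLi turns the dichlorovinyl ether by elimination and chlorine–lithium exchange into the lithium alkynyl ether, which is protonated.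

Step 10
Reactants: 14 2-(2-diazoacetyl)-5-methoxy-6-[3-(3-methylbut-2-en-1-yl)-4,5-bis(triisopropylsilyloxy)phenyl]-4H-pyran-4-one; 19 [2-(trimethylsilyl)ethoxy]ethyne
Product: 24 5-hydroxy-3-methoxy-2-[3-(3-methylbut-2-en-1-yl)-4,5-bis(triisopropylsilyloxy)phenyl]-7-[2-(trimethylsilyl)ethoxy]-4H-chromen-4-one, via pyranonylketene 20 (not isolated), via cyclobutenone 21 (not isolated), via dienylketene 22 (not isolated), via keto tautomer 23 (not isolated)
Conditions: 19 (3 equiv), 450 nm LEDs, degassed CH2Cl2, 20 °C, Ar; evaporate excess 19; PhMe, 90 °C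
Reagents that add atoms: none
Why: Danheiser benzannulation: light expels N2 from 14 and Wolff migration of the pyranonyl group gives ketene 20, whose electrophilic central carbon is attacked by the oxygen-free terminal carbon of 19 in a [2+2] cycloaddition to cyclobutenone 21; on warming, 4π-electrocyclic opening gives dienylketene 22, 6π-electrocyclisation onto C3 of the pyranone gives 23, and enolisation gives the phenol. The closest known reaction type is the photochemical aromatic annulation of aryl, heteroaryl and alkenyl diazomethyl ketones with alkoxy- and siloxyalkynes to fused resorcinol monoethers. Ring A is closed by a thermally allowed disrotatory 6π-electrocyclisation of the dienylketene, the four-membered ring being only a relay that opens reversibly until the cyclisation-competent geometry is drained by aromatisation. No stereocentre survives, since C1 of 21 and C4a of 23 end as sp2 carbons. The step needs the meta O5/O7 pattern, secured because the ketene carbonyl carbon (future C5–OH) bonds to the oxygen-free alkyne carbon (future C6–H), and it needs closure at C4a, secured because the other neighbour of C8a is the ring oxygen. Light of 450 nm enters only through the diazo ketone band, so the prenyl alkene and silyl ethers are not excited, and the excess of 19 intercepts the ketene before it can acylate anything else.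

Step 11
Reactants: 24 5-hydroxy-3-methoxy-2-[3-(3-methylbut-2-en-1-yl)-4,5-bis(triisopropylsilyloxy)phenyl]-7-[2-(trimethylsilyl)ethoxy]-4H-chromen-4-one
Product: 25 uralenol 3-methyl ether (2-[3,4-dihydroxy-5-(3-methylbut-2-en-1-yl)phenyl]-5,7-dihydroxy-3-methoxy-4H-chromen-4-one)
Conditions: TBAF (1 M in THF, 6 equiv), degassed THF, 0 °C → rt, Ar; AcOH quench
Reagents that add atoms: none
Why: Fluoride-mediated desilylation, in which Si–F bond formation cleaves both aryl silyl ethers and attack at the trimethylsilyl group triggers β-elimination of ethene from the 7-O-CH2CH2SiMe3 ether (the leaving 7-oxide being a vinylogous carboxylate), with no acid present that could close O4' onto the prenyl alkene.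

Compound list
1 | comenic acid (5-hydroxy-4-oxo-4H-pyran-2-carboxylic acid) | OC(=O)c1cc(=O)c(O)co1 | starting material
2 | 6-bromo-5-hydroxy-4-oxo-4H-pyran-2-carboxylic acid | OC(=O)c1cc(=O)c(O)c(Br)o1 | intermediate
3 | methyl 6-bromo-5-methoxy-4-oxo-4H-pyran-2-carboxylate | COC(=O)c1cc(=O)c(OC)c(Br)o1 | intermediate
4 | 3-bromo-5-chloro-2-hydroxybenzaldehyde | O=Cc1cc(Cl)cc(Br)c1O | starting material
5 | 3-bromo-5-chlorobenzene-1,2-diol | Oc1cc(Cl)cc(Br)c1O | intermediate
6 | 1-bromo-5-chloro-2,3-bis(triisopropylsilyloxy)benzene | Clc1cc(Br)c(O[Si](C(C)C)(C(C)C)C(C)C)c(O[Si](C(C)C)(C(C)C)C(C)C)c1 | intermediate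
7 | 1-bromo-3-methylbut-2-ene (prenyl bromide) | CC(C)=CCBr | starting material
8 | [5-chloro-2,3-bis(triisopropylsilyloxy)phenyl]magnesium chloride (not isolated) | Cl[Mg]c1cc(Cl)cc(O[Si](C(C)C)(C(C)C)C(C)C)c1O[Si](C(C)C)(C(C)C)C(C)C | intermediate
9 | 5-chloro-1-(3-methylbut-2-en-1-yl)-2,3-bis(triisopropylsilyloxy)benzene | CC(C)=CCc1cc(Cl)cc(O[Si](C(C)C)(C(C)C)C(C)C)c1O[Si](C(C)C)(C(C)C)C(C)C | intermediate
10 | 2-[3-(3-methylbut-2-en-1-yl)-4,5-bis(triisopropylsilyloxy)phenyl]-4,4,5,5-tetramethyl-1,3,2-dioxaborolane | CC(C)=CCc1cc(B2OC(C)(C)C(C)(C)O2)cc(O[Si](C(C)C)(C(C)C)C(C)C)c1O[Si](C(C)C)(C(C)C)C(C)C | intermediate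
11 | methyl 5-methoxy-6-[3-(3-methylbut-2-en-1-yl)-4,5-bis(triisopropylsilyloxy)phenyl]-4-oxo-4H-pyran-2-carboxylate (not isolated) | COC(=O)c1cc(=O)c(OC)c(-c2cc(CC=C(C)C)c(O[Si](C(C)C)(C(C)C)C(C)C)c(O[Si](C(C)C)(C(C)C)C(C)C)c2)o1 | intermediate
12 | 5-methoxy-6-[3-(3-methylbut-2-en-1-yl)-4,5-bis(triisopropylsilyloxy)phenyl]-4-oxo-4H-pyran-2-carboxylic acid | OC(=O)c1cc(=O)c(OC)c(-c2cc(CC=C(C)C)c(O[Si](C(C)C)(C(C)C)C(C)C)c(O[Si](C(C)C)(C(C)C)C(C)C)c2)o1 | intermediate
13 | 5-methoxy-6-[3-(3-methylbut-2-en-1-yl)-4,5-bis(triisopropylsilyloxy)phenyl]-4-oxo-4H-pyran-2-carbonyl chloride (not isolated) | ClC(=O)c1cc(=O)c(OC)c(-c2cc(CC=C(C)C)c(O[Si](C(C)C)(C(C)C)C(C)C)c(O[Si](C(C)C)(C(C)C)C(C)C)c2)o1 | intermediate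
14 | 2-(2-diazoacetyl)-5-methoxy-6-[3-(3-methylbut-2-en-1-yl)-4,5-bis(triisopropylsilyloxy)phenyl]-4H-pyran-4-one | [N-]=[N+]=CC(=O)c1cc(=O)c(OC)c(-c2cc(CC=C(C)C)c(O[Si](C(C)C)(C(C)C)C(C)C)c(O[Si](C(C)C)(C(C)C)C(C)C)c2)o1 | intermediate
15 | 2-(trimethylsilyl)ethanol | C[Si](C)(C)CCO | starting material
16 | trichloroethene | ClC=C(Cl)Cl | starting material
17 | (E)-1,2-dichloro-1-[2-(trimethylsilyl)ethoxy]ethene (not isolated) | C[Si](C)(C)CCO/C(Cl)=C\Cl | intermediate
18 | lithium [2-(trimethylsilyl)ethoxy]ethynide (not isolated) | [Li]C#COCC[Si](C)(C)C | intermediate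
19 | [2-(trimethylsilyl)ethoxy]ethyne | C#COCC[Si](C)(C)C | intermediate
20 | 5-methoxy-6-[3-(3-methylbut-2-en-1-yl)-4,5-bis(triisopropylsilyloxy)phenyl]-2-(2-oxoethenyl)-4H-pyran-4-one (pyranonylketene, not isolated) | O=C=Cc1cc(=O)c(OC)c(-c2cc(CC=C(C)C)c(O[Si](C(C)C)(C(C)C)C(C)C)c(O[Si](C(C)C)(C(C)C)C(C)C)c2)o1 | intermediate
21 | 5-methoxy-6-[3-(3-methylbut-2-en-1-yl)-4,5-bis(triisopropylsilyloxy)phenyl]-2-{4-oxo-2-[2-(trimethylsilyl)ethoxy]cyclobut-2-en-1-yl}-4H-pyran-4-one, racemic (not isolated) | O=C1C=C(OCC[Si](C)(C)C)C1c1cc(=O)c(OC)c(-c2cc(CC=C(C)C)c(O[Si](C(C)C)(C(C)C)C(C)C)c(O[Si](C(C)C)(C(C)C)C(C)C)c2)o1 | intermediate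
22 | 5-methoxy-6-[3-(3-methylbut-2-en-1-yl)-4,5-bis(triisopropylsilyloxy)phenyl]-2-{(1E)-4-oxo-2-[2-(trimethylsilyl)ethoxy]buta-1,3-dien-1-yl}-4H-pyran-4-one (dienylketene, ketenyl group cis to the pyranone, not isolated) | O=C=C/C(OCC[Si](C)(C)C)=C\c1cc(=O)c(OC)c(-c2cc(CC=C(C)C)c(O[Si](C(C)C)(C(C)C)C(C)C)c(O[Si](C(C)C)(C(C)C)C(C)C)c2)o1 | intermediate
23 | 3-methoxy-2-[3-(3-methylbut-2-en-1-yl)-4,5-bis(triisopropylsilyloxy)phenyl]-7-[2-(trimethylsilyl)ethoxy]-4aH-chromene-4,5-dione, racemic keto tautomer of 24 (not isolated) | COC1=C(c3cc(CC=C(C)C)c(O[Si](C(C)C)(C(C)C)C(C)C)c(O[Si](C(C)C)(C(C)C)C(C)C)c3)OC2=CC(OCC[Si](C)(C)C)=CC(=O)C2C1=O | intermediate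
24 | 5-hydroxy-3-methoxy-2-[3-(3-methylbut-2-en-1-yl)-4,5-bis(triisopropylsilyloxy)phenyl]-7-[2-(trimethylsilyl)ethoxy]-4H-chromen-4-one | COc1c(-c2cc(CC=C(C)C)c(O[Si](C(C)C)(C(C)C)C(C)C)c(O[Si](C(C)C)(C(C)C)C(C)C)c2)oc2cc(OCC[Si](C)(C)C)cc(O)c2c1=O | intermediate
25 | uralenol 3-methyl ether, 2-[3,4-dihydroxy-5-(3-methylbut-2-en-1-yl)phenyl]-5,7-dihydroxy-3-methoxy-4H-chromen-4-one (achiral) | COc1c(-c2cc(O)c(O)c(CC=C(C)C)c2)oc2cc(O)cc(O)c2c1=O | target

Total step count: 11. Longest linear sequence: 8 steps (steps 3, 4, 5, 6, 7, 8, 10 and 11).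

Steps most likely to fail

1. Step 10. Photolysis may not lead cleanly to Wolff migration: the excited diazo ketone may insert into solvent, or the aryl-pyranone may be excited and isomerise, so that no ketene meets 19. The fallback sets out from 14 and comes back at 21, making the same ketene in the dark by dehydrohalogenation. Silver-catalysed Wolff rearrangement of 14 in aqueous THF (PhCO2Ag, Et3N; Arndt–Eistert homologation) would give {5-methoxy-6-[3-(3-methylbut-2-en-1-yl)-4,5-bis(triisopropylsilyloxy)phenyl]-4-oxo-4H-pyran-2-yl}acetic acid F1. 1-Chloro-N,N,2-trimethylprop-1-en-1-amine would convert it into the corresponding acetyl chloride F2. Slow addition of Et3N to F2 and 19 in CH2Cl2 at rt would generate ketene 20 thermally and deliver cyclobutenone 21, from which the thermal part of step 10 would be run unchanged.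

2. Step 7. Hydroxide or phosphate may displace bromide from 3 by addition–elimination, or open the pyranone, faster than palladium inserts, and the activated ester may be lost before coupling. The fallback sets out from 10 and comes back at 12, moving the coupling to the alcohol oxidation level, where the ring is less electrophilic and no saponification is needed. Kojic acid would be brominated and O-methylated as in steps 1 and 2 to 6-bromokojic acid F3 and then 6-bromo-2-(hydroxymethyl)-5-methoxy-4H-pyran-4-one F4. Suzuki coupling of F4 with 10 (Pd(dppf)Cl2, K3PO4) would give the 2-(hydroxymethyl)-6-arylpyranone F5. TEMPO/PhI(OAc)2 in aqueous MeCN would oxidise F5 through the pyran-2-carbaldehyde F6 to acid 12.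

3. Step 5. Bromine–magnesium exchange at the bromide flanked by a triisopropylsilyloxy group may be slow, and some allyl transposition to the tertiary (reverse-prenyl) isomer may occur. The fallback sets out from 6 and comes back at 9 by inverting the polarity of the coupling. Suzuki–Miyaura coupling of bromide 6 with commercial 3-methylbut-2-enylboronic acid pinacol ester (Pd(OAc)2, a bulky biarylphosphine chosen for coupling at the primary allyl terminus, K3PO4, aqueous THF, 40 °C) would leave the C–Cl bond untouched and give 9 directly. No new intermediate arises.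

Further compounds
F1 | step 10 | {5-methoxy-6-[3-(3-methylbut-2-en-1-yl)-4,5-bis(triisopropylsilyloxy)phenyl]-4-oxo-4H-pyran-2-yl}acetic acid | OC(=O)Cc1cc(=O)c(OC)c(-c2cc(CC=C(C)C)c(O[Si](C(C)C)(C(C)C)C(C)C)c(O[Si](C(C)C)(C(C)C)C(C)C)c2)o1
F2 | step 10 | {5-methoxy-6-[3-(3-methylbut-2-en-1-yl)-4,5-bis(triisopropylsilyloxy)phenyl]-4-oxo-4H-pyran-2-yl}acetyl chloride | ClC(=O)Cc1cc(=O)c(OC)c(-c2cc(CC=C(C)C)c(O[Si](C(C)C)(C(C)C)C(C)C)c(O[Si](C(C)C)(C(C)C)C(C)C)c2)o1
F3 | step 7 | 6-bromokojic acid (6-bromo-5-hydroxy-2-(hydroxymethyl)-4H-pyran-4-one) | OCc1cc(=O)c(O)c(Br)o1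
F4 | step 7 | 6-bromo-2-(hydroxymethyl)-5-methoxy-4H-pyran-4-one | OCc1cc(=O)c(OC)c(Br)o1
F5 | step 7 | 2-(hydroxymethyl)-5-methoxy-6-[3-(3-methylbut-2-en-1-yl)-4,5-bis(triisopropylsilyloxy)phenyl]-4H-pyran-4-one | OCc1cc(=O)c(OC)c(-c2cc(CC=C(C)C)c(O[Si](C(C)C)(C(C)C)C(C)C)c(O[Si](C(C)C)(C(C)C)C(C)C)c2)o1
F6 | step 7 | 5-methoxy-6-[3-(3-methylbut-2-en-1-yl)-4,5-bis(triisopropylsilyloxy)phenyl]-4-oxo-4H-pyran-2-carbaldehyde | O=Cc1cc(=O)c(OC)c(-c2cc(CC=C(C)C)c(O[Si](C(C)C)(C(C)C)C(C)C)c(O[Si](C(C)C)(C(C)C)C(C)C)c2)o1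
F0 | step 5 | none | none
A1 | direct plan | 5-bromovanillin | COc1cc(C=O)cc(Br)c1O
A2 | direct plan | 3-(3-methylbut-2-en-1-yl)-4,5-bis(triisopropylsilyloxy)benzaldehyde | O=Cc1cc(CC=C(C)C)c(O[Si](C(C)C)(C(C)C)C(C)C)c(O[Si](C(C)C)(C(C)C)C(C)C)c1
A3 | direct plan | ethyl 2-methoxy-3-oxo-3-[3-(3-methylbut-2-en-1-yl)-4,5-bis(triisopropylsilyloxy)phenyl]propanoate (racemic) | CCOC(=O)C(OC)C(=O)c1cc(CC=C(C)C)c(O[Si](C(C)C)(C(C)C)C(C)C)c(O[Si](C(C)C)(C(C)C)C(C)C)c1
A4 | direct plan | phloroglucinol | Oc1cc(O)cc(O)c1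
A5 | direct plan | 5,7-dihydroxy-3-methoxy-2-[3-(3-methylbut-2-en-1-yl)-4,5-bis(triisopropylsilyloxy)phenyl]-4H-chromen-4-one | COc1c(-c2cc(CC=C(C)C)c(O[Si](C(C)C)(C(C)C)C(C)C)c(O[Si](C(C)C)(C(C)C)C(C)C)c2)oc2cc(O)cc(O)c2c1=O
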